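**Plan**
1. Nothing in the target resists closure and there is no stereocentre. The real cost of the obvious route is making two partners at different oxidation levels (acid and alcohol) separately and joining them with an activating agent.
2. Enabling feature: the ester has the pattern R–C(=O)–O–CH2–R, with the same R = 2-(3,4-dimethoxyphenyl)ethyl on the acyl carbon and on the O–CH2 carbon. Both halves are one veratryl–C3 skeleton and differ only in the oxidation level of C1 (Tishchenko pattern).
3. Retrosynthesis: cut the acyl C–O(alkyl) bond and level both C1 atoms to CH2OH, so that the two halves become one monomer, alcohol 3. Then cut the primary C–OH bond of 3 back to the terminal alkene carbon of methyl eugenol 1.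
4. Forward: anti-Markovnikov hydration of the allyl chain of 1 (step 1), then acceptorless dehydrogenative homodimerisation of 3 (step 2). Step 2 creates the carbonyl group and the ester C–O bond in one operation and joins the chain at the only possible place, with H2 as the sole coproduct.
5. No ring is formed in the route; both veratrole rings come intact from 1.
6. Stereochemistry: none has to be set (see remark).

Key step: step 2

Remark: the target SMILES holds no stereocentre and no stereogenic double bond, so the compound is achiral and "single enantiomer" means simply the compound itself.

**Step 1**
Reactants: 1 methyl eugenol (4-allyl-1,2-dimethoxybenzene)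
Product: 3 3-(3,4-dimethoxyphenyl)propan-1-ol, via B-alkyl-9-BBN adduct 2 (not isolated)
Conditions: 9-BBN (0.5 M in THF, 1.1 equiv), 0 °C → rt; then 3 M aq NaOH, 30 % H2O2, 0 °C → rt; distillation or chromatography
Reagents that add atoms: 9-borabicyclo[3.3.1]nonane, B1C2CCCC1CCC2 (boron cage stays only in 2, only H stays in 3); hydrogen peroxide, OO (hydroxyl oxygen of 3)
Why: Hydroboration–oxidation: the bulky dialkylborane places boron on the unhindered terminal carbon of the allyl group (anti-Markovnikov), and the alkaline peroxide 1,2-migration replaces C–B by C–O without touching the aryl methyl ethers; no stereocentre is formed.

**Step 2**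
Reactants: 3 3-(3,4-dimethoxyphenyl)propan-1-ol (two molecules per molecule of product)
Product: 6 3-(3,4-dimethoxyphenyl)propyl 3-(3,4-dimethoxyphenyl)propanoate, via aldehyde 4 (not isolated), via hemiacetal 5 (not isolated)
Conditions: [RuH(CO)(PNN*)] (commercial dearomatised pincer complex of 2-(di-tert-butylphosphinomethyl)-6-(diethylaminomethyl)pyridine, 0.5 mol %), dry toluene, reflux, open to a slow Ar stream, no base, no hydrogen acceptor
Reagents that add atoms: none
Why: The O–H bond of 3 adds across the dearomatised Ru–pincer arm (metal–ligand cooperation), β-hydride elimination releases aldehyde 4 and a Ru dihydride that expels H2 and re-forms the catalyst, and 4 is captured by a second molecule of 3 as hemiacetal 5, which is dehydrogenated in the same way to ester 6. This is the acceptorless dehydrogenative homocoupling of primary alcohols to symmetrical esters, the alcohol-level version of the Tishchenko reaction, which is well documented for unbranched primary alkanols and arylalkanols. No ring is closed and no stereocentre remains, since the carbinol carbon of 5 is transient and becomes the planar carbonyl carbon. The step needs chemoselectivity for hemiacetal dehydrogenation over aldol condensation, decarbonylation and acetal formation, and this should be secured by the base-free neutral medium and by the very low stationary concentration of 4 in a large excess of 3. No cross-selectivity problem can arise, because the acyl and alkoxy halves of 6 carry the same 2-(3,4-dimethoxyphenyl)ethyl group and a single alcohol in the flask can give only one ester, while the electron-rich veratrole rings, which halogen-based oxidative esterifications would attack, are inert to the ruthenium hydride. Sweeping H2 out of the refluxing toluene should drive the nearly thermoneutral equilibrium to the ester.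

**Compound list**
1 | methyl eugenol (4-allyl-1,2-dimethoxybenzene) | COc1ccc(CC=C)cc1OC | starting material
2 | 9-[3-(3,4-dimethoxyphenyl)propyl]-9-borabicyclo[3.3.1]nonane | COc1ccc(CCCB2C3CCCC2CCC3)cc1OC | intermediate (not isolated)
3 | 3-(3,4-dimethoxyphenyl)propan-1-ol | COc1ccc(CCCO)cc1OC | intermediate
4 | 3-(3,4-dimethoxyphenyl)propanal | COc1ccc(CCC=O)cc1OC | intermediate (not isolated)
5 | 3-(3,4-dimethoxyphenyl)-1-[3-(3,4-dimethoxyphenyl)propoxy]propan-1-ol (hemiacetal, racemic transient centre) | COc1ccc(CCCOC(O)CCc2ccc(OC)c(OC)c2)cc1OC | intermediate (not isolated)
6 | 3-(3,4-dimethoxyphenyl)propyl 3-(3,4-dimethoxyphenyl)propanoate (CNP0122973.0, achiral) | COc1ccc(CCCOC(=O)CCc2ccc(OC)c(OC)c2)cc1OC | target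

**Total step count:** 2. **Longest linear sequence:** 2. Alcohol 3 is also sold, so the route can shrink to the key step alone.

**Steps most likely to fail.** The route has only two steps, so both are ranked and no third step remains to be listed.

1. Step 2. The dehydrogenation may stall at partial conversion. Possible causes are catalyst deactivation (decarbonylation of the transient aldehyde at ruthenium, or poisoning by traces of water, peroxide or boron residues from step 1) and poor H2 removal. If the aldehyde then accumulates, aldol self-condensation may set in. The fallback gives up the dimerisation and makes the ester bond by classical acyl transfer. It sets out from 3. One half of the material is oxidised with TEMPO (cat.)/PhI(OAc)2 in MeCN–H2O to 3-(3,4-dimethoxyphenyl)propanoic acid F1. This acid is joined to the other half of 3 by Steglich esterification (DCC, cat. DMAP, CH2Cl2, 0 °C → rt). The fallback comes back to the route at 6.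

2. Step 1. Boron may leak to the internal alkene carbon, which leads to the secondary alcohol. Separation of the diol and boron residues may also be incomplete, which would later burden the ruthenium catalyst. The fallback installs the oxygen by hydride abstraction from the electron-rich arylpropene instead of by hydrometalation. It sets out from 1. DDQ (2.2 equiv) in wet dioxane abstracts the benzylic hydride, water adds to the terminal carbon of the conjugated cation, and a second oxidation gives (E)-3-(3,4-dimethoxyphenyl)prop-2-enal F2. Here the regiochemistry is fixed by conjugation with the veratrole ring. Exhaustive hydrogenation (H2, Raney Ni, EtOH) then reduces C=C and C=O. The fallback comes back to the route at 3.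

**Further compounds**
F1 | step 2 | 3-(3,4-dimethoxyphenyl)propanoic acid | COc1ccc(CCC(=O)O)cc1OC
F2 | step 1 | (E)-3-(3,4-dimethoxyphenyl)prop-2-enal | COc1ccc(/C=C/C=O)cc1OC
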